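The runs are simulated with made-up constants, and the scatter is random.

If the run is repeated, the thing to watch is whether target stops climbing before the run ends.

in all of them: gas 72 mM (held)
- Monday's: electrophile 0.44 M; run made earlier
- alpha: electrophile 0.40 M; time 6.0 min
- eta: electrophile 0.60 M; time 6.0 min
- delta: electrophile 0.80 M; time 6.0 min
- zeta: electrophile 1.2 M; time 6.0 min
- gamma: electrophile 2.0 M; time 6.0 min

- Monday's (time / min: target / %): 0.667: 1.5; 1.33: 3.8; 2.00: 6.0; 2.50: 7.3; 3.00: 8.8; 4.00: 11.4

(standard deviation of a reading: 0.3 percentage points)

1. [target] at the end for alpha, eta, delta, zeta, gamma, in this order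
2. how the row runs (falls all the way / rises, then falls / hardly changes / rises all the way / falls, then rises)

- at the start none of the gas is in solution
- "hardly changes" means that all values lie within two and a half points (for a concentration: within two and a half percent of the largest)

Monday's curve sags. Target's share of the charge grows at 0.0338 min⁻¹ from 0.667 min to 2.00 min, but at 0.0270 min⁻¹ from there to 4.00 min. With a scatter of 0.3 percentage points, this is a loose reading.

I read the sag as electrophile consuming target, so I write: rate of [target] = s[electrophile] − κ[electrophile][target]. The gain is pseudo-first-order in electrophile, and s is its constant. That slope falls off at 0.134 min⁻¹. Dividing by Monday's charge of 0.44 M gives my reading κ = 0.305 M⁻¹ min⁻¹, the loss constant, the fraction of target lost per minute per molar electrophile. Running the slope back to the start gives my reading s = 0.0404 min⁻¹.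

Holding electrophile at its charge, I integrate: [target] = (s/κ)(1 − exp(−t/τ)), with τ = 1/(κ[electrophile]). My plateau s/κ reads 0.132 M.

Now the settings. Time: alpha's τ is 8.21 min, longer than the 6.0 min run, so by hand more time still pays in alpha. Charge: gamma's τ is 1.64 min, shorter than the run, so by hand gamma sits near the plateau. Gas: its saturation concentration is 72 mM in each of these flasks, so I keep s unchanged. That is an assumption.

| flask | my [target] at the end |
|---|---|
| alpha | 0.0687 M |
| eta | 0.0882 M |
| delta | 0.102 M |
| zeta | 0.118 M |
| gamma | 0.129 M |

The forecast gives 0.063 M, 0.078 M, 0.088 M, 0.1 M and 0.105 M, lower than my gamma value, with the shape rises all the way, and adds: “A turnover is possible, but I expect a still slightly rising curve.”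

The flasks give 0.0640 M, 0.0748 M, 0.0791 M, 0.0781 M and 0.0656 M: the row rises, then falls, turning at an electrophile charge of 0.94 M.

    electrophile + nucleophile → acid set free + target (k = 0.0140 M⁻¹ s⁻¹)
    nucleophile + acid set free ⇌ protonated nucleophile, settled at all times (K = 390 M⁻¹)
    gas ⇌ nucleophile, rate k3*(csat - [nucleophile]) (kL = 0.0300 s⁻¹)
    electrophile + target → side product (k = 0.00590 M⁻¹ s⁻¹)

In alpha at the end, target is made 2.10 times as fast as it is used up, and my τ of 8.21 min is longer than the run. In gamma, my τ of 1.64 min is shorter than the run, yet target at the end stands at 0.0656 M, half my plateau, with nucleophile at 0.0295 M against 0.0566 M in alpha at the end.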